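**Plan**

- Retrosynthesis: the 4'-O-acetyl group is removed last; ring C is then cut at O1–C2 and C4–C4a, which gives phloroglucinol (ring A) and an aryl 2-methoxy-3-oxopropanoate.
- The keto ester is cut at its ArC(=O)–CH(OMe) bond into an acyl imidazolide and a methoxymalonate half-ester; the two aryl–prenyl bonds lead back to methyl 4-hydroxybenzoate and two equivalents of prenyl bromide.
- Forward: ring B is diprenylated, saponified and acetylated, the three-carbon chain is attached by a decarboxylative Claisen acylation, ring C is closed onto ring A in one thermal step, and the acetate is removed.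
- Enabling feature: ring A is threefold-symmetric phloroglucinol, so every ring carbon is equivalent and flanked by two hydroxyls, and C2, C3 (with its methoxy group) and C4 map onto the ketone, α-carbon and ester carbon of the keto ester.
- Stereochemistry: the target has no stereocentre and no stereogenic alkene; the racemic α-carbon of the keto ester ends as sp2 C3.

Key step: step 6

Remark: phloroglucinol is used as the anhydrous triol (the commercial dihydrate is dried before use), and the ester alkyl group of the keto ester is a spectator that leaves as the alcohol in the key step.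

**Step 1**
Reactants: 1 methyl 4-hydroxybenzoate; 2 prenyl bromide (1-bromo-3-methylbut-2-ene)
Product: 4 methyl 4-hydroxy-3,5-bis(3-methylbut-2-enyl)benzoate, via monoprenylated phenol 3 (not isolated)
Conditions: NaH (2.4 equiv in all, two portions), 2 (2.4 equiv in all, two portions), toluene, 0 °C to rt
Reagents that add atoms: prenyl bromide (second equivalent of 2), CC(C)=CCBr
Why: Ortho C-alkylation of a sodium phenoxide in a non-polar solvent, where the tight ion aggregate shields oxygen, should send the primary allylic bromide to the ring carbons next to the oxygen (SN2, linear prenyl), the para position being blocked by the ester and the second equivalent of base and bromide taking 3 on to 4.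

**Step 2**
Reactants: 4 methyl 4-hydroxy-3,5-bis(3-methylbut-2-enyl)benzoate
Product: 5 4-hydroxy-3,5-bis(3-methylbut-2-enyl)benzoic acid
Conditions: NaOH (2 M aq), MeOH, reflux; then 1 M HCl, 0 °C, to pH 3
Reagents that add atoms: sodium hydroxide, [Na+].[OH-]
Why: Ester saponification; the prenyl groups are inert to hydroxide and a brief cold acidification should not trigger addition of the phenol to the alkenes.

**Step 3**
Reactants: 5 4-hydroxy-3,5-bis(3-methylbut-2-enyl)benzoic acid
Product: 7 4-acetoxy-3,5-bis(3-methylbut-2-enyl)benzoic acid, via mixed acetic anhydride 6 (not isolated)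
Conditions: Ac2O (excess), pyridine, DMAP (cat.), rt; then H2O, THF, rt
Reagents that add atoms: acetic anhydride, CC(=O)OC(C)=O
Why: DMAP-catalysed O-acetylation reaches even the flanked phenol, and the mixed carboxylic–acetic anhydride formed in passing should be hydrolysed by aqueous pyridine at its acetyl carbonyl while the hindered aryl acetate stays.

**Step 4**
Reactants: 8 dimethyl 2-methoxymalonate
Product: 9 potassium methyl 2-methoxymalonate (potassium 2,3-dimethoxy-3-oxopropanoate)
Conditions: KOH (1.0 equiv), MeOH, 0 °C to rt; concentrate, triturate with Et2O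
Reagents that add atoms: potassium hydroxide, [K+].[OH-]
Why: Mono-saponification of a malonic diester, in which the first carboxylate deactivates the remaining ester so that one equivalent of hydroxide should stop at the half-ester salt.

**Step 5**
Reactants: 7 4-acetoxy-3,5-bis(3-methylbut-2-enyl)benzoic acid; 9 potassium methyl 2-methoxymalonate
Product: 12 methyl (2RS)-3-[4-acetoxy-3,5-bis(3-methylbut-2-enyl)phenyl]-2-methoxy-3-oxopropanoate, via acyl imidazolide 10 (not isolated), via aroylmalonic half-ester 11 (not isolated)
Conditions: 7, CDI (1.1 equiv), THF, rt; 9 (1.8 equiv), MgCl2 (1.8 equiv), Et3N (2.5 equiv), MeCN, rt; combine, rt to 45 °C; then cold 1 M HCl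
Reagents that add atoms: none
Why: Masamune–Brooks decarboxylative Claisen acylation, in which the chelated magnesium enolate of the half-ester is C-acylated by the acyl imidazolide and loss of CO2 from 11 drives the reaction, under conditions mild enough to spare the flanked aryl acetate and the prenyl groups.

**Step 6**
Reactants: 12 methyl (2RS)-3-[4-acetoxy-3,5-bis(3-methylbut-2-enyl)phenyl]-2-methoxy-3-oxopropanoate; 13 phloroglucinol (benzene-1,3,5-triol)
Product: 17 4-[5,7-dihydroxy-3-methoxy-4-oxochromen-2-yl]-2,6-bis(3-methylbut-2-enyl)phenyl acetate, via aroyl(methoxy)ketene 14 (not isolated), via 2-hydroxyaryl 1,3-diketone 15 (not isolated), via cyclic hemiketal 16 (not isolated)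
Conditions: 13 (1.5 equiv), neat melt, 240 °C, argon sweep, 30–45 min (or solvent-free microwave heating, a few minutes)
Reagents that add atoms: none
Why: On heating, 12 expels methanol to give the α-oxoketene 14, whose ketene carbon is attacked by a ring carbon of phloroglucinol (C4–C4a bond) to give, after tautomerisation, the 2-hydroxyaryl 1,3-diketone 15. An ortho phenol oxygen of 15 then adds to the aroyl carbonyl (O1–C2 bond, 6-exo-trig) to form hemiketal 16, and loss of water turns ring C into the 4-pyranone. The closest known reaction type is the Mentzer pyrone synthesis, the acid-free thermal condensation of phenols with β-keto esters to chromones, which with phloroglucinol and aroylacetates leads to 5,7-dihydroxyflavones. No stereocentre is created, since the racemic α-carbon of 12 ends as sp2 C3 carrying the methoxy group. The step needs chromone formation (ester carbon to ring carbon) to win over Pechmann coumarin formation (ketone carbon to ring carbon), which the absence of acid and the fast thermal ketene formation should secure, while the threefold symmetry of 13 leaves a single possible regioisomer. The acetate, shielded by its two ortho prenyl groups, should keep the 4'-oxygen from adding to the neighbouring alkenes in the melt.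

**Step 7**
Reactants: 17 4-[5,7-dihydroxy-3-methoxy-4-oxochromen-2-yl]-2,6-bis(3-methylbut-2-enyl)phenyl acetate
Product: 18 5,7-dihydroxy-2-[4-hydroxy-3,5-bis(3-methylbut-2-enyl)phenyl]-3-methoxychromen-4-one (CNP0205726.0)
Conditions: K2CO3 (3 equiv), MeOH, argon, 0 °C to rt; then cold 1 M HCl to pH 4–5
Reagents that add atoms: none
Why: Base-mediated methanolysis (transesterification) of an aryl acetate, which should leave the C3 methyl ether, the prenyl groups and the chromone core untouched at room temperature under inert gas.

**Compound list**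

1 | methyl 4-hydroxybenzoate | COC(=O)c1ccc(O)cc1 | starting material
2 | prenyl bromide (1-bromo-3-methylbut-2-ene) | CC(C)=CCBr | starting material
3 | methyl 4-hydroxy-3-(3-methylbut-2-enyl)benzoate | COC(=O)c1ccc(O)c(CC=C(C)C)c1 | intermediate
4 | methyl 4-hydroxy-3,5-bis(3-methylbut-2-enyl)benzoate | COC(=O)c1cc(CC=C(C)C)c(O)c(CC=C(C)C)c1 | intermediate
5 | 4-hydroxy-3,5-bis(3-methylbut-2-enyl)benzoic acid | OC(=O)c1cc(CC=C(C)C)c(O)c(CC=C(C)C)c1 | intermediate
6 | acetic 4-acetoxy-3,5-bis(3-methylbut-2-enyl)benzoic anhydride | CC(=O)OC(=O)c1cc(CC=C(C)C)c(OC(C)=O)c(CC=C(C)C)c1 | intermediate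
7 | 4-acetoxy-3,5-bis(3-methylbut-2-enyl)benzoic acid | CC(=O)Oc1c(CC=C(C)C)cc(C(=O)O)cc1CC=C(C)C | intermediate
8 | dimethyl 2-methoxymalonate | COC(C(=O)OC)C(=O)OC | starting material
9 | potassium methyl 2-methoxymalonate (potassium 2,3-dimethoxy-3-oxopropanoate) | COC(C(=O)OC)C(=O)[O-].[K+] | intermediate
10 | 4-(imidazol-1-ylcarbonyl)-2,6-bis(3-methylbut-2-enyl)phenyl acetate | CC(=O)Oc1c(CC=C(C)C)cc(C(=O)n2ccnc2)cc1CC=C(C)C | intermediate
11 | 2-[4-acetoxy-3,5-bis(3-methylbut-2-enyl)benzoyl]-2-methoxymalonic acid monomethyl ester (racemic) | COC(=O)C(OC)(C(=O)O)C(=O)c1cc(CC=C(C)C)c(OC(C)=O)c(CC=C(C)C)c1 | intermediate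
12 | methyl (2RS)-3-[4-acetoxy-3,5-bis(3-methylbut-2-enyl)phenyl]-2-methoxy-3-oxopropanoate (racemic, enolisable) | COC(=O)C(OC)C(=O)c1cc(CC=C(C)C)c(OC(C)=O)c(CC=C(C)C)c1 | intermediate
13 | phloroglucinol (benzene-1,3,5-triol) | Oc1cc(O)cc(O)c1 | starting material
14 | 4-(2-methoxy-3-oxoprop-2-enoyl)-2,6-bis(3-methylbut-2-enyl)phenyl acetate (aroyl methoxy ketene) | COC(=C=O)C(=O)c1cc(CC=C(C)C)c(OC(C)=O)c(CC=C(C)C)c1 | intermediate
15 | 1-[4-acetoxy-3,5-bis(3-methylbut-2-enyl)phenyl]-2-methoxy-3-(2,4,6-trihydroxyphenyl)propane-1,3-dione (racemic) | COC(C(=O)c1c(O)cc(O)cc1O)C(=O)c1cc(CC=C(C)C)c(OC(C)=O)c(CC=C(C)C)c1 | intermediate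
16 | 4-[2,5,7-trihydroxy-3-methoxy-4-oxochroman-2-yl]-2,6-bis(3-methylbut-2-enyl)phenyl acetate (racemic mixture of diastereomers) | COC1C(=O)c2c(O)cc(O)cc2OC1(O)c1cc(CC=C(C)C)c(OC(C)=O)c(CC=C(C)C)c1 | intermediate
17 | 4-[5,7-dihydroxy-3-methoxy-4-oxochromen-2-yl]-2,6-bis(3-methylbut-2-enyl)phenyl acetate | COc1c(-c2cc(CC=C(C)C)c(OC(C)=O)c(CC=C(C)C)c2)oc2cc(O)cc(O)c2c1=O | intermediate
18 | 5,7-dihydroxy-2-[4-hydroxy-3,5-bis(3-methylbut-2-enyl)phenyl]-3-methoxychromen-4-one | COc1c(-c2cc(CC=C(C)C)c(O)c(CC=C(C)C)c2)oc2cc(O)cc(O)c2c1=O | target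

**Step count**

Total: 7 steps. Longest linear sequence: 6 steps (1, 2, 3, 5, 6, 7); step 4 is a one-step side branch.

**Steps most likely to fail**

Step 6. The melt may divert to Pechmann-type attack of the ring carbon on the ketone. At 240 °C the acetyl group may also migrate to the polyphenol, after which the freed 4'-oxygen can add to a prenyl alkene, or the prenyl groups may degrade. The fallback sets out from 7 and builds ring C by an Allan–Robinson condensation instead. Acid 7 would be dehydrated with DCC (0.5 equiv, CH2Cl2) to 4-acetoxy-3,5-bis(3-methylbut-2-enyl)benzoic anhydride F1. An excess of this anhydride would be heated with commercial 2-methoxy-1-(2,4,6-trihydroxyphenyl)ethan-1-one (COCC(=O)c1c(O)cc(O)cc1O) and Et3N in a sealed tube at about 160 °C. O-aroylation, C-aroylation at the methoxymethyl carbon and cyclodehydration should give the flavone, expected chiefly as 2-[4-acetoxy-3,5-bis(3-methylbut-2-enyl)phenyl]-5-hydroxy-3-methoxy-4-oxochromen-7-yl 4-acetoxy-3,5-bis(3-methylbut-2-enyl)benzoate F2. Brief treatment of this ester with KOH in aqueous MeOH and cold acidification would cleave the aroyl ester and both acetates, so the path comes back to the route at 18.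

Step 1. The para-ester phenoxide is a weak carbon nucleophile, so O-alkylation, stalling at the monoprenyl stage or over-alkylation to dienones may dominate. The fallback sets out from 2 and uses a more carbon-nucleophilic phenol. Commercial 4-iodophenol (Oc1ccc(I)cc1) would be diprenylated with two equivalents of 2 and NaH in toluene to 4-iodo-2,6-bis(3-methylbut-2-enyl)phenol F3. Methoxycarbonylation of this iodide [PdCl2(PPh3)2 (cat.), CO (1 atm), MeOH, Et3N, 70 °C] would then install the ester, and the path comes back at 4.

Step 5. C-acylation of the fully substituted methoxymalonate carbon may be slow or reversible (retro-Claisen by imidazole), and the liberated imidazole may slowly cleave the aryl acetate. The fallback sets out from 7 (through 10, made as in step 5) and introduces the methoxy group after the carbon–carbon bond. Imidazolide 10 would be combined with commercial potassium methyl malonate (COC(=O)CC(=O)[O-].[K+]), MgCl2 and Et3N to give 2-[4-acetoxy-3,5-bis(3-methylbut-2-enyl)benzoyl]malonic acid monomethyl ester F4, which loses CO2 to methyl 3-[4-acetoxy-3,5-bis(3-methylbut-2-enyl)phenyl]-3-oxopropanoate F5. Diazo transfer with 4-acetamidobenzenesulfonyl azide and Et3N in MeCN would give methyl 3-[4-acetoxy-3,5-bis(3-methylbut-2-enyl)phenyl]-2-diazo-3-oxopropanoate F6. O–H insertion of the carbenoid from this diazo ester into methanol [Rh2(OAc)4 (cat.), MeOH, CH2Cl2, rt] would then bring the path back at 12.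

**Further compounds**

F1 | step 6 | 4-acetoxy-3,5-bis(3-methylbut-2-enyl)benzoic anhydride | CC(=O)Oc1c(CC=C(C)C)cc(cc1CC=C(C)C)C(=O)OC(=O)c1cc(CC=C(C)C)c(OC(C)=O)c(CC=C(C)C)c1
F2 | step 6 | 2-[4-acetoxy-3,5-bis(3-methylbut-2-enyl)phenyl]-5-hydroxy-3-methoxy-4-oxochromen-7-yl 4-acetoxy-3,5-bis(3-methylbut-2-enyl)benzoate | COc1c(-c2cc(CC=C(C)C)c(OC(C)=O)c(CC=C(C)C)c2)oc2cc(OC(=O)c3cc(CC=C(C)C)c(OC(C)=O)c(CC=C(C)C)c3)cc(O)c2c1=O
F3 | step 1 | 4-iodo-2,6-bis(3-methylbut-2-enyl)phenol | CC(C)=CCc1cc(I)cc(CC=C(C)C)c1O
F4 | step 5 | 2-[4-acetoxy-3,5-bis(3-methylbut-2-enyl)benzoyl]malonic acid monomethyl ester (racemic) | COC(=O)C(C(=O)O)C(=O)c1cc(CC=C(C)C)c(OC(C)=O)c(CC=C(C)C)c1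
F5 | step 5 | methyl 3-[4-acetoxy-3,5-bis(3-methylbut-2-enyl)phenyl]-3-oxopropanoate | COC(=O)CC(=O)c1cc(CC=C(C)C)c(OC(C)=O)c(CC=C(C)C)c1
F6 | step 5 | methyl 3-[4-acetoxy-3,5-bis(3-methylbut-2-enyl)phenyl]-2-diazo-3-oxopropanoate | COC(=O)C(=[N+]=[N-])C(=O)c1cc(CC=C(C)C)c(OC(C)=O)c(CC=C(C)C)c1
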